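**Plan**

- Numbering: C1 is the ArO–CH2 carbon, C3 the chain carbinol, and ring A is C6–C11 (C6 = CH bearing the chain, C7 = C(Me)OH, C10 = C=O, C11 = CMe2).
- Retrosynthetic cuts, in order: the C1–O aryl ether; one C11–CH3 bond (traced to a CH2 bridging C10 and C11 in a siloxycyclopropane); the C7–O bond (traced to C7–CHO); then C6–C7 and C8–C9 of ring A together; finally C6=C11, which leads back to an aldehyde made from (R)-linalool.
- Enabling feature: ring A is a cyclohexanone whose C10 oxygen lies 1,4 to the oxygen-bearing quaternary C7, with the C6 methine (H, chain) next to C7. This is the pattern left when a 2-silyloxy-1,3-diene C9=C10(OSi)–C11(Me)=C6 adds across C8=C7 of 2-methylacrolein.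
- Forward: the linalool chain (C1–C6) is extended by Wittig olefination and enol silylation to the diene; ring A, the only ring to be built, closes in the cycloaddition; the enol silane then delivers the second C11 methyl and the C10 ketone, the formyl group becomes the C7 hydroxyl, and umbelliferone is attached last.
- Stereochemistry: C3 is carried unchanged from (R)-linalool; C7 comes from the catalyst-controlled face of the enal, C6 from the endo mode of the (E)-diene, and the C7–O bond forms with retention.

Key step: step 6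

Assumption: the (S)-configured oxazaborolidinium catalyst is taken to bind 2-methylacrolein through the formyl C–H···O contact and to cover the si face of C7; should the sense prove opposite, the (R)-catalyst would be used with no other change.

**Step 1**
Reactants: 1 (R)-linalool
Product: 2 (R)-3,7-dimethyloct-6-ene-1,3-diol
Conditions: 9-BBN (2.2 equiv), THF, 0 °C to rt; then NaOH aq., H2O2, 0 °C
Reagents that add atoms: hydrogen peroxide, OO
Why: Hydroboration–oxidation with the bulky 9-BBN should take the monosubstituted vinyl group anti-Markovnikov and leave the trisubstituted alkene, and the C3 stereocentre is not touched.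

**Step 2**
Reactants: 2 (R)-3,7-dimethyloct-6-ene-1,3-diol
Product: 3 (R)-3,7-dimethyl-1,3-bis(triethylsilyloxy)oct-6-ene
Conditions: TESOTf (2.5 equiv), 2,6-lutidine, CH2Cl2, −78 to 0 °C
Reagents that add atoms: triethylsilyl trifluoromethanesulfonate, CC[Si](CC)(CC)OS(=O)(=O)C(F)(F)F
Why: Silyl triflate silylation covers the primary and the tertiary hydroxyl in one operation with weakly Lewis-basic ethers that should not compete for the boron catalyst and that fall off together in step 9.

**Step 3**
Reactants: 3 (R)-3,7-dimethyl-1,3-bis(triethylsilyloxy)oct-6-ene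
Product: 4 (R)-4-methyl-4,6-bis(triethylsilyloxy)hexanal
Conditions: O3, CH2Cl2, −78 °C; then PPh3, −78 °C to rt
Reagents that add atoms: ozone, [O-][O+]=O
Why: Ozonolysis with reductive work-up cleaves the only remaining alkene to the C6 aldehyde, which cannot close to a lactol because the C3 oxygen is silylated.

**Step 4**
Reactants: 4 (R)-4-methyl-4,6-bis(triethylsilyloxy)hexanal; 5 3-(triphenylphosphoranylidene)butan-2-one
Product: 6 (3E,7R)-3,7-dimethyl-7,9-bis(triethylsilyloxy)non-3-en-2-one
Conditions: toluene, 90 °C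
Reagents that add atoms: none
Why: Wittig olefination with the stabilised, α-branched acyl ylide should form C6=C11 with the (E) geometry (acetyl trans to the chain) that the diene needs.

**Step 5**
Reactants: 6 (3E,7R)-3,7-dimethyl-7,9-bis(triethylsilyloxy)non-3-en-2-one
Product: 7 (3E,7R)-2-(tert-butyldimethylsilyloxy)-3,7-dimethyl-7,9-bis(triethylsilyloxy)nona-1,3-diene
Conditions: TBSOTf, Et3N, CH2Cl2, −78 to 0 °C
Reagents that add atoms: tert-butyldimethylsilyl trifluoromethanesulfonate, CC(C)(C)[Si](C)(C)OS(=O)(=O)C(F)(F)F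
Why: Soft enolisation of the methyl ketone (kinetic enol silylation at the acetyl CH3, the only sp3 α-carbon) should give the cross-conjugated 2-silyloxydiene without touching the C11=C6 geometry.

**Step 6**
Reactants: 7 (3E,7R)-2-(tert-butyldimethylsilyloxy)-3,7-dimethyl-7,9-bis(triethylsilyloxy)nona-1,3-diene; 8 2-methylacrolein (methacrolein)
Product: 9 (1S,2R)-4-(tert-butyldimethylsilyloxy)-1,3-dimethyl-2-[(3R)-3-methyl-3,5-bis(triethylsilyloxy)pentyl]cyclohex-3-ene-1-carbaldehyde
Conditions: 8 (3 equiv), (S)-1-(2-methylphenyl)-3,3-diphenyltetrahydro-1H,3H-pyrrolo[1,2-c][1,3,2]oxazaborole (20 mol%), (CF3SO2)2NH (17 mol%), CH2Cl2, −78 to −40 °C; Et3N quench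
Reagents that add atoms: none
Why: The N-protonated oxazaborolidine binds the formyl oxygen of 8 (s-trans enal, formyl C–H···O contact to the ring oxygen) and diene 7 adds in a concerted but asynchronous [4+2] cycloaddition in which C9, the enol-silane terminus, bonds to C8 ahead of C6 to C7. The closest known reaction type is the oxazaborolidinium-catalysed Diels–Alder reaction of 2-methylacrolein with 2-silyloxy-1,3-dienes. Ring A closes in this single suprafacial [4π+2π] event, C8–C9 and C6–C7 forming together, so no separate cyclisation is needed. C7 is set by the catalyst, whose phenyl group covers the si face of the bound enal so that the diene adds to the re face (7S), and C6 is set relative to C7 by the endo orientation of the formyl group with the (E)-configured C11=C6 bond, which places CHO cis to the side chain (6R). The step needs para/ortho regioselectivity, endo selectivity and ring closure in preference to open-chain Mukaiyama–Michael addition; the C10 silyloxy group and the C6 alkyl group both make C9 the nucleophilic terminus, an acyclic diene has no bridging CH2 to force the enal methyl into the endo position, and the bulky silyl group together with the low temperature should keep silyl transfer slow.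

**Step 7**
Reactants: 9 (1S,2R)-4-(tert-butyldimethylsilyloxy)-1,3-dimethyl-2-[(3R)-3-methyl-3,5-bis(triethylsilyloxy)pentyl]cyclohex-3-ene-1-carbaldehyde
Product: 10 (2R,3S)-6-(tert-butyldimethylsilyloxy)-1,3-dimethyl-2-[(3R)-3-methyl-3,5-bis(triethylsilyloxy)pentyl]bicyclo[4.1.0]heptane-3-carbaldehyde (cis-fused cyclopropane, face of addition left open)
Conditions: Et2Zn, CH2I2, CH2Cl2, 0 °C to rt
Reagents that add atoms: diiodomethane, ICI
Why: Simmons–Smith cyclopropanation (diethylzinc variant) should add the electrophilic carbenoid EtZnCH2I to the electron-rich tetrasubstituted enol ether C10=C11 and spare the electrophilic formyl group, and the two new cyclopropane centres are erased in step 9, so the face of addition does not matter.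

**Step 8**
Reactants: 10 (2R,3S)-6-(tert-butyldimethylsilyloxy)-1,3-dimethyl-2-[(3R)-3-methyl-3,5-bis(triethylsilyloxy)pentyl]bicyclo[4.1.0]heptane-3-carbaldehyde
Product: 12 (2R,3S)-6-(tert-butyldimethylsilyloxy)-1,3-dimethyl-2-[(3R)-3-methyl-3,5-bis(triethylsilyloxy)pentyl]bicyclo[4.1.0]heptan-3-ol, via tertiary formate 11 (not isolated)
Conditions: mCPBA, NaHCO3, CH2Cl2, 0 °C to rt; then K2CO3, MeOH, 0 °C
Reagents that add atoms: 3-chloroperoxybenzoic acid, OOC(=O)c1cccc(Cl)c1
Why: In this Baeyer–Villiger oxidation the fully substituted C7 should migrate in preference to hydride and with retention, the C10 ketone is still masked as the siloxycyclopropane so that only the aldehyde can react, and methanolysis of the formate frees the C7 carbinol.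

**Step 9**
Reactants: 12 (2R,3S)-6-(tert-butyldimethylsilyloxy)-1,3-dimethyl-2-[(3R)-3-methyl-3,5-bis(triethylsilyloxy)pentyl]bicyclo[4.1.0]heptan-3-ol
Product: 14 (3R,4S)-3-[(3R)-3,5-dihydroxy-3-methylpentyl]-4-hydroxy-2,2,4-trimethylcyclohexan-1-one, via cyclopropanol tetraol 13 (not isolated)
Conditions: Bu4NF (5 equiv), THF, 0 °C to rt; then NaOH aq., MeOH, 50 °C
Reagents that add atoms: none
Why: Fluoride removes all three silyl groups and base then opens the cyclopropanolate at the C10–CH2 bond, the cleavage that places the developing negative charge on the primary carbon, so the former carbenoid carbon becomes the second C11 methyl and C10 the ketone (Conia-type methylation by cyclopropanol ring opening).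

**Step 10**
Reactants: 14 (3R,4S)-3-[(3R)-3,5-dihydroxy-3-methylpentyl]-4-hydroxy-2,2,4-trimethylcyclohexan-1-one; 15 umbelliferone (7-hydroxycoumarin)
Product: 16 7-{[(3R)-3-hydroxy-5-[(1R,6S)-6-hydroxy-2,2,6-trimethyl-3-oxocyclohexyl]-3-methylpentyl]oxy}-2H-chromen-2-one (target)
Conditions: PPh3, DIAD, THF, 0 °C to rt
Reagents that add atoms: none
Why: In this Mitsunobu etherification the acidic phenol should displace the activated primary C1 oxyphosphonium, while the two tertiary alcohols are too hindered to be activated and no stereocentre is involved.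

**Compound list**

1 | (R)-linalool | C=C[C@](C)(O)CCC=C(C)C | starting material
2 | (R)-3,7-dimethyloct-6-ene-1,3-diol | OCC[C@](C)(O)CCC=C(C)C | intermediate
3 | (R)-3,7-dimethyl-1,3-bis(triethylsilyloxy)oct-6-ene | CC[Si](CC)(CC)OCC[C@](C)(O[Si](CC)(CC)CC)CCC=C(C)C | intermediate
4 | (R)-4-methyl-4,6-bis(triethylsilyloxy)hexanal | O=CCC[C@@](C)(O[Si](CC)(CC)CC)CCO[Si](CC)(CC)CC | intermediate
5 | 3-(triphenylphosphoranylidene)butan-2-one | CC(=O)C(C)=P(c1ccccc1)(c1ccccc1)c1ccccc1 | starting material
6 | (3E,7R)-3,7-dimethyl-7,9-bis(triethylsilyloxy)non-3-en-2-one | CC(=O)/C(C)=C/CC[C@@](C)(O[Si](CC)(CC)CC)CCO[Si](CC)(CC)CC | intermediate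
7 | (3E,7R)-2-(tert-butyldimethylsilyloxy)-3,7-dimethyl-7,9-bis(triethylsilyloxy)nona-1,3-diene | C=C(O[Si](C)(C)C(C)(C)C)/C(C)=C/CC[C@@](C)(O[Si](CC)(CC)CC)CCO[Si](CC)(CC)CC | intermediate
8 | 2-methylacrolein (methacrolein) | CC(=C)C=O | starting material
9 | (1S,2R)-4-(tert-butyldimethylsilyloxy)-1,3-dimethyl-2-[(3R)-3-methyl-3,5-bis(triethylsilyloxy)pentyl]cyclohex-3-ene-1-carbaldehyde | CC1=C(O[Si](C)(C)C(C)(C)C)CC[C@](C)(C=O)[C@@H]1CC[C@@](C)(O[Si](CC)(CC)CC)CCO[Si](CC)(CC)CC | intermediate
10 | (2R,3S)-6-(tert-butyldimethylsilyloxy)-1,3-dimethyl-2-[(3R)-3-methyl-3,5-bis(triethylsilyloxy)pentyl]bicyclo[4.1.0]heptane-3-carbaldehyde (cyclopropane carbons C1 and C6 undefined) | CC12CC2(O[Si](C)(C)C(C)(C)C)CC[C@](C)(C=O)[C@@H]1CC[C@@](C)(O[Si](CC)(CC)CC)CCO[Si](CC)(CC)CC | intermediate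
11 | (2R,3S)-6-(tert-butyldimethylsilyloxy)-1,3-dimethyl-2-[(3R)-3-methyl-3,5-bis(triethylsilyloxy)pentyl]bicyclo[4.1.0]heptan-3-yl formate | CC12CC2(O[Si](C)(C)C(C)(C)C)CC[C@](C)(OC=O)[C@@H]1CC[C@@](C)(O[Si](CC)(CC)CC)CCO[Si](CC)(CC)CC | intermediate
12 | (2R,3S)-6-(tert-butyldimethylsilyloxy)-1,3-dimethyl-2-[(3R)-3-methyl-3,5-bis(triethylsilyloxy)pentyl]bicyclo[4.1.0]heptan-3-ol | CC12CC2(O[Si](C)(C)C(C)(C)C)CC[C@](C)(O)[C@@H]1CC[C@@](C)(O[Si](CC)(CC)CC)CCO[Si](CC)(CC)CC | intermediate
13 | (4S,5R)-5-[(3R)-3,5-dihydroxy-3-methylpentyl]-4,6-dimethylbicyclo[4.1.0]heptane-1,4-diol | CC12CC2(O)CC[C@](C)(O)[C@@H]1CC[C@@](C)(O)CCO | intermediate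
14 | (3R,4S)-3-[(3R)-3,5-dihydroxy-3-methylpentyl]-4-hydroxy-2,2,4-trimethylcyclohexan-1-one | CC1(C)C(=O)CC[C@](C)(O)[C@@H]1CC[C@@](C)(O)CCO | intermediate
15 | umbelliferone (7-hydroxycoumarin) | O=c1ccc2ccc(O)cc2o1 | starting material
16 | 7-{[(3R)-3-hydroxy-5-[(1R,6S)-6-hydroxy-2,2,6-trimethyl-3-oxocyclohexyl]-3-methylpentyl]oxy}-2H-chromen-2-one | CC1(C)C(=O)CC[C@](C)(O)[C@@H]1CC[C@@](C)(O)CCOc1ccc2ccc(=O)oc2c1 | target

**Step count and risks**

Total: 10 steps. Longest linear sequence: 10 steps, from (R)-linalool (1) to 16.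

Steps most likely to fail:

1. Step 6. The encumbered 1,2,3-trisubstituted diene may add too slowly to the catalyst-bound 2-methylacrolein, so that protodesilylation of the diene, open-chain Mukaiyama–Michael addition and leakage through the exo mode erode yield and selectivity. The fallback sets out from 7 and keeps the same two ring bonds but changes the dienophile and the way the C7 oxygen is introduced. Diene 7 would be combined with the more reactive 2-bromoacrolein (BrC(=C)C=O) under the same (S)-oxazaborolidinium activation, (S)-1-(2-methylphenyl)-3,3-diphenyltetrahydro-1H,3H-pyrrolo[1,2-c][1,3,2]oxazaborole with (CF3SO2)2NH, at −90 °C, to give the bromo aldehyde F1 (formyl cis to the chain). NaBH4 in MeOH would reduce it to the bromohydrin F2, and K2CO3 in MeOH would close the spiro-epoxide F3 with inversion at C7, which puts the oxygen cis to the chain. LiEt3BH would open the epoxide at its CH2 carbon to the tertiary carbinol F4, in which C7 carries its methyl and hydroxyl and the enol silane is intact. Cyclopropanation of F4 with Et2Zn and CH2I2 rejoins the route at 12. This path also avoids exposing an aldehyde in steps 7 and 8.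

2. Step 7. The hindered tetrasubstituted enol ether may be cyclopropanated slowly, leaving time for the zinc reagents to consume the formyl group (ethyl transfer, Lewis acid-mediated aldol with the enol silane). The fallback sets out from 9 and replaces the cyclopropane by regiospecific enolate methylation. NaBH4 would reduce 9 to the primary alcohol F5. MeLi (2.5 equiv, THF, 0 °C to rt) would cleave the enol silane to the lithium enolate, which MeI with DMPU would methylate at C11 to give the 2,2-dimethyl ketone F6. Dess–Martin periodinane would return the aldehyde F7. Buffered mCPBA would convert the aldehyde to the formate F8 ahead of the hindered ketone, K2CO3 in MeOH would free the carbinol F9, and Bu4NF would remove the two silyl ethers to rejoin the route at 14.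

3. Step 8. Hydride may migrate in place of C7 in the peracid adduct, giving the carboxylic acid, or acid set free from the peracid may open the siloxycyclopropane early. The fallback sets out from 10 and turns the aldehyde into a methyl ketone, for which migration of the tertiary carbon is the only realistic course. MeMgBr would add to 10 to give the secondary alcohol F10 (mixture of carbinol epimers), and Dess–Martin periodinane would oxidise it to the methyl ketone F11. CF3CO3H buffered with Na2HPO4 would then give the tertiary acetate F12 with retention at C7. Methanolysis with NaOMe in MeOH rejoins the route at 12.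

**Further compounds**

F1 | step 6 | (1R,2R)-1-bromo-4-(tert-butyldimethylsilyloxy)-3-methyl-2-[(3R)-3-methyl-3,5-bis(triethylsilyloxy)pentyl]cyclohex-3-ene-1-carbaldehyde | CC1=C(O[Si](C)(C)C(C)(C)C)CC[C@](Br)(C=O)[C@@H]1CC[C@@](C)(O[Si](CC)(CC)CC)CCO[Si](CC)(CC)CC
F2 | step 6 | bromohydrin, the 1-(hydroxymethyl) analogue of F1 | CC1=C(O[Si](C)(C)C(C)(C)C)CC[C@](Br)(CO)[C@@H]1CC[C@@](C)(O[Si](CC)(CC)CC)CCO[Si](CC)(CC)CC
F3 | step 6 | spiro-epoxide at C7 (oxygen cis to the chain) with the enol silane intact | CC1=C(O[Si](C)(C)C(C)(C)C)CC[C@]2(OC2)[C@@H]1CC[C@@](C)(O[Si](CC)(CC)CC)CCO[Si](CC)(CC)CC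
F4 | step 6 | (1S,2R)-4-(tert-butyldimethylsilyloxy)-1,3-dimethyl-2-[(3R)-3-methyl-3,5-bis(triethylsilyloxy)pentyl]cyclohex-3-en-1-ol | CC1=C(O[Si](C)(C)C(C)(C)C)CC[C@](C)(O)[C@@H]1CC[C@@](C)(O[Si](CC)(CC)CC)CCO[Si](CC)(CC)CC
F5 | step 7 | primary alcohol from reduction of the formyl group of 9 | CC1=C(O[Si](C)(C)C(C)(C)C)CC[C@](C)(CO)[C@@H]1CC[C@@](C)(O[Si](CC)(CC)CC)CCO[Si](CC)(CC)CC
F6 | step 7 | 4-(hydroxymethyl)-2,2,4-trimethylcyclohexanone bearing the bis(triethylsilyloxy) chain at C3 | CC1(C)C(=O)CC[C@](C)(CO)[C@@H]1CC[C@@](C)(O[Si](CC)(CC)CC)CCO[Si](CC)(CC)CC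
F7 | step 7 | keto aldehyde, the 4-formyl analogue of F6 | CC1(C)C(=O)CC[C@](C)(C=O)[C@@H]1CC[C@@](C)(O[Si](CC)(CC)CC)CCO[Si](CC)(CC)CC
F8 | step 7 | keto formate, the C7 formate of F9 | CC1(C)C(=O)CC[C@](C)(OC=O)[C@@H]1CC[C@@](C)(O[Si](CC)(CC)CC)CCO[Si](CC)(CC)CC
F9 | step 7 | (3R,4S)-4-hydroxy-2,2,4-trimethyl-3-[(3R)-3-methyl-3,5-bis(triethylsilyloxy)pentyl]cyclohexan-1-one | CC1(C)C(=O)CC[C@](C)(O)[C@@H]1CC[C@@](C)(O[Si](CC)(CC)CC)CCO[Si](CC)(CC)CC
F10 | step 8 | secondary alcohol from methyl addition to the formyl group of 10 | CC12CC2(O[Si](C)(C)C(C)(C)C)CC[C@](C)(C(C)O)[C@@H]1CC[C@@](C)(O[Si](CC)(CC)CC)CCO[Si](CC)(CC)CC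
F11 | step 8 | methyl ketone, the 3-acetyl analogue of 10 | CC12CC2(O[Si](C)(C)C(C)(C)C)CC[C@](C)(C(C)=O)[C@@H]1CC[C@@](C)(O[Si](CC)(CC)CC)CCO[Si](CC)(CC)CC
F12 | step 8 | tertiary acetate, the C7 acetate of 12 | CC12CC2(O[Si](C)(C)C(C)(C)C)CC[C@](C)(OC(C)=O)[C@@H]1CC[C@@](C)(O[Si](CC)(CC)CC)CCO[Si](CC)(CC)CC
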